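The easy step comes first: I read how fast the electrophile goes at the start, then what slows it.

| flask | electrophile | nucleophile | remark | time |
|---|---|---|---|---|
| maple | 4.2 mM | 26 mM | run made earlier |  |
| oak | 48 mM | 26 mM | run made earlier |  |
| Sunday's | 10 mM | 26.0 mM |  | 1.5 h |
| Tuesday's | 30 mM | 26.0 mM |  | 1.5 h |
| Saturday's | 6.0 mM | 26.0 mM |  | 1.5 h |
| Friday's | 20 mM | 26.0 mM |  | 1.5 h |
| Monday's | 60 mM | 26.0 mM |  | 1.5 h |

| run | time / min | target / % | electrophile / % |
|---|---|---|---|
| maple | 10.0 | 26.7 | 73.7 |
| maple | 20.0 | 38.5 | 60.5 |
| maple | 30.0 | 44.1 | 51.5 |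
| maple | 40.0 | 48.7 | 43.9 |
| maple | 50.0 | 51.2 | 40.5 |
| maple | 60.0 | 50.9 | 35.4 |
| oak | 4.00 | 11.0 | 91.2 |
| oak | 12.0 | 17.4 | 82.4 |
| oak | 20.0 | 22.0 | 77.7 |
| oak | 30.0 | 18.7 | 76.9 |
| oak | 50.0 | 22.0 | 76.2 |
| oak | 60.0 | 18.2 | 75.4 |

(readings scatter by 1 percentage point)

- the numbers in the tables scatter with a standard deviation of 1 percentage point
- on the list of suspects stand: target -> over-reaction product; 2 nucleophile -> homo dimer; electrophile + nucleophile -> acid set free + target; nucleophile + acid set free <-> protonated nucleophile

- the flasks put in order of amount of target, in percent of the electrophile charged, best first, at 1.5 h (Sunday's / Tuesday's / Saturday's / Friday's / Monday's)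
- the same order at 20 min (Sunday's / Tuesday's / Saturday's / Friday's / Monday's)
- the amount of target, in percent of the electrophile charged of the flask you put first, at 1.5 h
- the amount of target, in percent of the electrophile charged of the flask you put last, at 1.5 h

Maple's first reading gives an apparent first-order constant (pseudo-first-order, with the nucleophile charged in excess) of 0.0305 min⁻¹, a half-life of 22.7 min. Between 40.0 min and 60.0 min the constant reads 0.0108 min⁻¹, slower by a factor of 2.82. Oak starts at 0.0230 min⁻¹, but from 20.0 min to 60.0 min it reads 7.51 × 10⁻⁴ min⁻¹, a factor of 30.7. That factor is rough, because the drop behind it is 2.3 percentage points with a scatter of 1 point.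

The slowing adds up, so I count half-lives lived. Maple has lived 1.50 by 60.0 min and is still moving, while oak, with the larger charge, has nearly stopped at 0.407. With the nucleophile charge held, I take the half-lives at the stop to go inversely with the electrophile charge. My half-life allowance, half-lives at the stop times the charge, is 19.6 mM.

| Flask | Half-lives allowed |
|---|---|
| Saturday's | 3.26 |
| Sunday's | 1.96 |
| Friday's | 0.978 |
| Tuesday's | 0.652 |
| Monday's | 0.326 |

Maple's late constant carried on to 1.5 h gives about 1.96 half-lives. Saturday's allowance exceeds that, Sunday's about meets it, and Monday's falls far short. I commit to Monday's keeping 79.8% of its electrophile, with Saturday's first and Monday's last. Oak was close to its stop by 20.0 min, so I expect the same order at 20 min.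

The forecast gives Saturday's > Sunday's > Friday's > Tuesday's > Monday's at 1.5 h and Saturday's > Sunday's > Friday's > Tuesday's > Monday's at 20 min, with 50% and 13%, holding that “Each electrophile uses two nucleophiles because the freed acid locks one up”.

The flasks give Saturday's > Sunday's > Friday's > Tuesday's > Monday's at 1.5 h and Saturday's > Sunday's > Friday's > Tuesday's > Monday's at 20 min, with 48.5% and 13.7%.

    target → over-reaction product (k = 0.00532 min⁻¹)
    2 nucleophile → homo dimer (k = 0.720 M⁻¹ min⁻¹)
    electrophile + nucleophile → acid set free + target (k = 1.43 M⁻¹ min⁻¹)
    nucleophile + acid set free ⇌ protonated nucleophile, settled at all times (K = 45000 M⁻¹)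

Watch the electrophile reading flatten. Monday's has 79.1% left at 1.50 h, against my 79.8%, with 0.480% of its nucleophile still free. Monday's target is low mainly because of the falling level of nucleophile: with that level held, the same flask gives 68.2% instead of 13.7%. Tuesday's allowance of 0.652 half-lives reckons 63.6% of its electrophile left, and at 1.50 h the flask has 64.1%.

(Readings and results are simulated with constants of no real substance, and the scatter is random.)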